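**Retrosynthetic overview**

1. Mollicellin A is traced back (MnO2, then Tamao–Fleming oxidation) to a depsidone with an oxasilole fused to ring A: the adjacent hydroxyl and formyl carbons are unmasked from one aryl C–Si bond and one ArCH2–O–Si bond.
2. The oxasilole depsidone is disconnected to a triyne by a rhodium-catalysed (2+2+2) cyclotrimerization that forms three ring A C–C bonds and closes ring A, lactone ring B and the oxasilole in one operation.
3. Feature used: every ring A carbon can be an alkyne carbon. C(O-aryl)/C(CH2O) come from an ynol ether on O6 of ring C, C(Si, later OH)/C(H) from an ethynylsilane tied through Si–O–CH2, and C(CH3)/C(C=O) from a but-2-ynoate on O7; the ortho oxygens O6/O7 of ring C are the second tether.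
4. The triyne comes from 6,7-dihydroxy-2,2,5-trimethylchroman-4-one (rings C and D): the 7-OH is allylated, the hindered 6-OH becomes the ynol ether (CuI coupling with a 1,1-dibromoalkene, then elimination), the silyl tether is installed, and allyl is exchanged for but-2-ynoyl.
5. Rings C/D come from 2,4-dihydroxy-6-methylbenzaldehyde (Dakin oxidation) and 3-methylbut-2-enoic acid (Friedel–Crafts/oxa-Michael). Ring order: C (bought), D, then A and B together. The target has no stereocentre.

Key step: step 12

Assumption: 2,4-dihydroxy-6-methylbenzaldehyde (the formylation product of orcinol) is taken as a purchasable starting material.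
Assumption: the bromoenol ether of step 5 is drawn as the Z isomer (the C–Br bond trans to the CH2 group couples first); either geometry would converge on the same alkyne.

**Route**

Step 1
Reactants: 1 2,4-dihydroxy-6-methylbenzaldehyde
Product: 3 6-methylbenzene-1,2,4-triol, via aryl formate 2 (not isolated)
Conditions: 30% aq. H2O2, H3BO3, H2SO4 (cat.), THF, rt, under Ar; aq. Na2S2O4 work-up, crude used at once
Reagents that add atoms: hydrogen peroxide, OO
Why: Dakin oxidation: the hydroperoxide adduct of the aldehyde should rearrange with aryl migration, which the ortho and para hydroxyl groups favour, the formate is hydrolysed in the aqueous acid, and boric acid holds the new catechol as a borate against further oxidation.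

Step 2
Reactants: 3 6-methylbenzene-1,2,4-triol; 4 3-methylbut-2-enoic acid
Product: 6 6,7-dihydroxy-2,2,5-trimethylchroman-4-one, via aryl enone 5 (not isolated)
Conditions: P2O5/MeSO3H (1:10 w/w), 70 °C, under Ar
Reagents that add atoms: none
Why: Friedel–Crafts acylation followed by intramolecular oxa-Michael addition: acylation should go to C5 of the triol, the free position that is ortho to one hydroxyl and para to another without lying between two oxygens (the preference shown by orcinol and by 3,4-dialkoxyphenols), and the neighbouring 4-OH then closes ring D by 6-endo-trig addition, while isomers from attack at C3 would carry a chelated 5-OH and should separate on silica.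

Step 3
Reactants: 6 6,7-dihydroxy-2,2,5-trimethylchroman-4-one
Product: 7 7-(allyloxy)-6-hydroxy-2,2,5-trimethylchroman-4-one
Conditions: allyl bromide (1.05 equiv), K2CO3 (1.0 equiv), DMF, 0 °C to rt
Reagents that add atoms: allyl bromide, C=CCBr
Why: Williamson ether synthesis under acidity control: one equivalent of base should ionize only the 7-OH, which is para to the ring D carbonyl and unhindered, whereas the 6-OH is meta to the carbonyl and flanked by the 5-methyl group.

Step 4
Reactants: 8 (tert-butyldimethylsilyloxy)acetaldehyde
Product: 9 tert-butyl[(3,3-dibromoprop-2-en-1-yl)oxy]dimethylsilane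
Conditions: CBr4, PPh3, zinc dust, CH2Cl2, rt; then 8, 0 °C to rt
Reagents that add atoms: carbon tetrabromide, BrC(Br)(Br)Br
Why: Ramirez dibromoolefination (first stage of the Corey–Fuchs sequence): the ylide Ph3P=CBr2 converts the aldehyde to the 1,1-dibromoalkene, and the zinc variant avoids Ph3PBr2 and so spares the silyl ether.

Step 5
Reactants: 7 7-(allyloxy)-6-hydroxy-2,2,5-trimethylchroman-4-one; 9 tert-butyl[(3,3-dibromoprop-2-en-1-yl)oxy]dimethylsilane
Product: 10 (Z)-7-(allyloxy)-6-{[1-bromo-3-(tert-butyldimethylsilyloxy)prop-1-en-1-yl]oxy}-2,2,5-trimethylchroman-4-one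
Conditions: CuI (copper monoiodide, 10 mol %), 2,2'-bipyridine (20 mol %), K3PO4, toluene, 110 °C; 9 in excess
Reagents that add atoms: none
Why: Ullmann-type CuI-catalysed C–O coupling of a phenol with a 1,1-dibromoalkene: the C–Br bond trans to the CH2OTBS group should react and the second bromide is kept for the elimination, an excess of 9 suppresses double substitution to the ketene acetal, and the allyl ether is well below its Claisen temperature.

Step 6
Reactants: 10 (Z)-bromoenol ether
Product: 11 7-(allyloxy)-6-{[3-(tert-butyldimethylsilyloxy)prop-1-yn-1-yl]oxy}-2,2,5-trimethylchroman-4-one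
Conditions: KOtBu (2.2 equiv), THF, 0 °C; pH 7 buffer
Reagents that add atoms: none
Why: Base-induced anti dehydrobromination of the 1-bromoenol ether (H and Br are trans in the Z isomer) should give the aryl ynol ether, the ketone being only enolized reversibly by the extra base, while low temperature and short contact guard against propargyl–allenyl isomerization.

Step 7
Reactants: 11 silyl-protected ynol ether
Product: 12 7-(allyloxy)-6-[(3-hydroxyprop-1-yn-1-yl)oxy]-2,2,5-trimethylchroman-4-one
Conditions: TBAF (1.1 equiv), THF, 0 °C; pH 7 buffer
Reagents that add atoms: none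
Why: Fluoride desilylation: TBAF cleaves the primary TBS ether under basic conditions to which the aryl ynol ether, the allyl ether and the ketone are inert, and the neutral work-up avoids acid-induced hydration or Meyer–Schuster-type rearrangement of the 3-hydroxy ynol ether.

Step 8
Reactants: 13 dichlorodiisopropylsilane; 14 ethynylmagnesium bromide
Product: 15 chloro(ethynyl)diisopropylsilane
Conditions: 13 (1.5 equiv), THF, 0 °C to rt; distillation
Reagents that add atoms: none
Why: Grignard substitution at silicon: one chloride of the hindered dichlorosilane, used in excess, is replaced by the acetylide, the second substitution being much slower at the diisopropyl-substituted silicon.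

Step 9
Reactants: 12 propargylic alcohol; 15 chloro(ethynyl)diisopropylsilane
Product: 16 7-(allyloxy)-6-{[3-(ethynyldiisopropylsilyloxy)prop-1-yn-1-yl]oxy}-2,2,5-trimethylchroman-4-one
Conditions: imidazole, CH2Cl2, 0 °C to rt
Reagents that add atoms: none
Why: Silyl ether formation from a primary alcohol, a chlorosilane and imidazole, in a basic medium that protects the ynol ether, the two isopropyl groups making the alkynylsilyl ether robust enough for the next two steps.

Step 10
Reactants: 16 allyl-protected diyne
Product: 17 6-{[3-(ethynyldiisopropylsilyloxy)prop-1-yn-1-yl]oxy}-7-hydroxy-2,2,5-trimethylchroman-4-one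
Conditions: Pd(PPh3)4 (5 mol %), morpholine (3 equiv), THF, rt; pH 7 buffer, used at once
Reagents that add atoms: none
Why: Tsuji–Trost deallylation: zerovalent palladium ionizes the allyl aryl ether (the phenoxide para to the ketone is a good leaving group) and morpholine traps the π-allyl complex, which leaves the ynol ether, the terminal alkyne and the Si–O bond alone, and the phenol is acylated at once because an acidic OH beside the ynol ether could add to it.

Step 11
Reactants: 17 phenol diyne; 18 but-2-ynoic acid
Product: 20 7-(but-2-ynoyloxy)-6-{[3-(ethynyldiisopropylsilyloxy)prop-1-yn-1-yl]oxy}-2,2,5-trimethylchroman-4-one, via but-2-ynoic anhydride 19 (not isolated)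
Conditions: 18 (2.2 equiv), DCC (1.1 equiv), CH2Cl2, 0 °C; then 17, iPr2NEt, DMAP (5 mol %), −20 to 0 °C
Reagents that add atoms: none
Why: Acylation of a phenol with a preformed symmetrical anhydride under amine base and DMAP catalysis, in which the strong carboxylic acid never meets the acid-labile ynol ether because DCC converts it to the anhydride beforehand, and the low temperature limits amine addition to the ynoate and isomerization to the allenoate.

Step 12
Reactants: 20 triyne
Product: 21 oxasilole-fused depsidone (ring A carries Si(iPr)2 at the future hydroxyl carbon and OCH2 at the future formyl carbon, joined in a 2,2-diisopropyl-1,2-oxasilole)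
Conditions: RhCl(PPh3)3 (10 mol %), toluene, 80 °C, slow addition of 20, final concentration about 2 mM
Reagents that add atoms: none
Why: Monovalent rhodium (RhCl(PPh3)3 after loss of PPh3) should couple oxidatively the two alkynes joined by the three-atom CH2–O–Si tether to a trivalent rhodacyclopentadiene, which forms the bond between the CH2O-bearing and the Si-bearing carbons and closes the five-membered oxasilole; the but-2-ynoate held on the neighbouring O7 then inserts into the Rh–C bond at the aryloxy carbon, which closes the seven-membered lactone ring B, and reductive elimination joins the methyl-bearing carbon to the CH carbon and closes ring A as a benzene ring. The closest known reaction type is the rhodium- or cobalt-catalysed intramolecular cyclotrimerization of triynes with a temporary Si–O tether, with aryl ynol ethers and alkynoate esters both established as partners; the seven-membered ester tether is the untested element. No stereocentre is formed. Regiochemistry needs no control beyond the two tethers, which allow a single connectivity; the selectivity needed is intramolecular insertion of the ynoate against capture of the metallacycle by a second triyne, and it is secured by the ortho placement of O6 and O7 on the rigid ring C, by the pairing of an electron-poor ynoate with an electron-rich metallacycle, and by slow addition at high dilution.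

Step 13
Reactants: 21 oxasilole-fused depsidone
Product: 22 depsidone carrying OH and CH2OH on adjacent ring A carbons (mollicellin A with CH2OH in place of CHO)
Conditions: 30% aq. H2O2, KF, KHCO3, THF/DMF, rt to 40 °C
Reagents that add atoms: hydrogen peroxide, OO
Why: Tamao–Fleming oxidation: fluoride and hydroperoxide add to the cyclic alkoxysilane, the aryl group migrates from silicon to oxygen at the same ring carbon, and hydrolysis frees the phenol and the benzylic alcohol, with bicarbonate buffering, a methanol-free medium and mild warming meant to spare the aryl lactone.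

Step 14
Reactants: 22 hydroxymethyl phenol
Product: 23 mollicellin A
Conditions: activated MnO2 (excess), CH2Cl2, rt
Reagents that add atoms: none
Why: MnO2 oxidation of a benzylic alcohol: the heterogeneous oxidant should convert the salicyl alcohol to the hydrogen-bonded salicylaldehyde without touching the phenol, the lactone or the ketone and without over-oxidation.

**Compound list**

1 | 2,4-dihydroxy-6-methylbenzaldehyde | Cc1cc(O)cc(O)c1C=O | starting material
2 | 2,4-dihydroxy-6-methylphenyl formate | Cc1cc(O)cc(O)c1OC=O | intermediate
3 | 6-methylbenzene-1,2,4-triol | Cc1cc(O)cc(O)c1O | intermediate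
4 | 3-methylbut-2-enoic acid | CC(C)=CC(=O)O | starting material
5 | 1-(2,4,5-trihydroxy-6-methylphenyl)-3-methylbut-2-en-1-one | CC(C)=CC(=O)c1c(C)c(O)c(O)cc1O | intermediate
6 | 6,7-dihydroxy-2,2,5-trimethylchroman-4-one | Cc1c(O)c(O)cc2OC(C)(C)CC(=O)c12 | intermediate
7 | 7-(allyloxy)-6-hydroxy-2,2,5-trimethylchroman-4-one | C=CCOc1cc2OC(C)(C)CC(=O)c2c(C)c1O | intermediate
8 | (tert-butyldimethylsilyloxy)acetaldehyde | CC(C)(C)[Si](C)(C)OCC=O | starting material
9 | tert-butyl[(3,3-dibromoprop-2-en-1-yl)oxy]dimethylsilane | CC(C)(C)[Si](C)(C)OCC=C(Br)Br | intermediate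
10 | (Z)-7-(allyloxy)-6-{[1-bromo-3-(tert-butyldimethylsilyloxy)prop-1-en-1-yl]oxy}-2,2,5-trimethylchroman-4-one | C=CCOc1cc2OC(C)(C)CC(=O)c2c(C)c1O/C(Br)=C/CO[Si](C)(C)C(C)(C)C | intermediate
11 | 7-(allyloxy)-6-{[3-(tert-butyldimethylsilyloxy)prop-1-yn-1-yl]oxy}-2,2,5-trimethylchroman-4-one | C=CCOc1cc2OC(C)(C)CC(=O)c2c(C)c1OC#CCO[Si](C)(C)C(C)(C)C | intermediate
12 | 7-(allyloxy)-6-[(3-hydroxyprop-1-yn-1-yl)oxy]-2,2,5-trimethylchroman-4-one | C=CCOc1cc2OC(C)(C)CC(=O)c2c(C)c1OC#CCO | intermediate
13 | dichlorodiisopropylsilane | CC(C)[Si](Cl)(Cl)C(C)C | starting material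
14 | ethynylmagnesium bromide | C#C[Mg]Br | starting material
15 | chloro(ethynyl)diisopropylsilane | CC(C)[Si](Cl)(C#C)C(C)C | intermediate
16 | 7-(allyloxy)-6-{[3-(ethynyldiisopropylsilyloxy)prop-1-yn-1-yl]oxy}-2,2,5-trimethylchroman-4-one | C=CCOc1cc2OC(C)(C)CC(=O)c2c(C)c1OC#CCO[Si](C(C)C)(C(C)C)C#C | intermediate
17 | 6-{[3-(ethynyldiisopropylsilyloxy)prop-1-yn-1-yl]oxy}-7-hydroxy-2,2,5-trimethylchroman-4-one | Oc1cc2OC(C)(C)CC(=O)c2c(C)c1OC#CCO[Si](C(C)C)(C(C)C)C#C | intermediate
18 | but-2-ynoic acid | CC#CC(=O)O | starting material
19 | but-2-ynoic anhydride | CC#CC(=O)OC(=O)C#CC | intermediate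
20 | 7-(but-2-ynoyloxy)-6-{[3-(ethynyldiisopropylsilyloxy)prop-1-yn-1-yl]oxy}-2,2,5-trimethylchroman-4-one (triyne) | CC#CC(=O)Oc1cc2OC(C)(C)CC(=O)c2c(C)c1OC#CCO[Si](C(C)C)(C(C)C)C#C | intermediate
21 | oxasilole-fused depsidone (Si on the future hydroxyl carbon, OCH2 on the future formyl carbon of ring A) | Cc1cc2c(CO[Si]2(C(C)C)C(C)C)c2c1C(=O)Oc1cc3OC(C)(C)CC(=O)c3c(C)c1O2 | intermediate
22 | depsidone with OH and CH2OH on adjacent ring A carbons | Cc1cc(O)c(CO)c2c1C(=O)Oc1cc3OC(C)(C)CC(=O)c3c(C)c1O2 | intermediate
23 | mollicellin A | Cc1cc(O)c(C=O)c2c1C(=O)Oc1cc3c(c(C)c1O2)C(=O)CC(C)(C)O3 | target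

**Step count and risks**

Total step count: 14. Longest linear sequence: 12 steps (steps 1, 2, 3, 5, 6, 7, 9, 10, 11, 12, 13, 14).

Steps most likely to fail:

Step 12. The tethered ynoate must adopt the less stable ester conformation to reach the metallacycle, so oligomerization or dimerization of the terminal alkyne may outrun closure of the seven-membered lactone. Fallback: the ester bond is taken out of the cycloaddition and ring B is closed last by lactonization. It sets out from diyne 16 and acid 18 and comes back at 21. Acid 18 is esterified with allyl alcohol (DCC, DMAP, CH2Cl2) to allyl but-2-ynoate F1. Diyne 16 and F1 are cyclotrimerized bimolecularly ([Rh(cod)2]BF4, rac-BINAP, CH2Cl2, rt), which should give the allyl ester diaryl ether F2, in which ring A already carries the oxasilole, the methyl group and the ester beside the aryloxy carbon. The orientation of F1 is no longer fixed by a tether, so the isomer with the ester beside the ring A CH would have to be separated. Pd(PPh3)4 and morpholine then remove the allyl ether and the allyl ester in one operation to give the hydroxy acid F3. Lactonization of the 7-OH onto the ring A carboxyl (2-chloro-1-methylpyridinium iodide, Et3N, CH2Cl2, high dilution), the usual closing step of depsidone syntheses, returns to 21.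

Step 5. C–O bond formation at a phenol flanked by a methyl and an allyloxy group may be too slow, so that 9 decomposes at 110 °C before coupling. Fallback: the C–O bond is made with a small electrophile and the alkyne is built afterwards by organolithium chemistry, with the ketone masked. It sets out from phenol 7 and comes back at alcohol 12. Phenol 7 is heated with trichloroethylene and K2CO3 in DMF (addition to dichloroacetylene formed in the flask) to give the (E)-1,2-dichlorovinyl ether F4. The ketone is masked as its silyl enol ether (TBSOTf, Et3N, CH2Cl2, 0 °C) to give the 4-silyloxychromene F5. n-Butyllithium (2.2 equiv, THF, −78 °C) converts the dichlorovinyl ether to the lithium aryloxyacetylide by elimination and chlorine–lithium exchange, and paraformaldehyde traps it as the propargylic alcohol F6. TBAF (THF, 0 °C) cleaves the silyl enol ether and returns the ketone in 12. This route also saves the TBS ether of the main sequence.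

Step 13. Hydroperoxide may attack the aryl lactone carbonyl and open ring B faster than it oxidizes the hindered diisopropylsilicon, and the electron-poor aryl group may migrate slowly. Fallback: the tether is redesigned with a diethylsilicon, whose benzoxasilole should be oxidized by bicarbonate-buffered peroxide at room temperature without fluoride. It sets out from alcohol 12 and Grignard reagent 14 and comes back at diol 22. Dichlorodiethylsilane and 14 give chloro(diethyl)ethynylsilane F7. Alcohol 12 is silylated with F7 (imidazole, CH2Cl2) to the diethylsilyl diyne F8. Deallylation as in step 10 gives the phenol F9, and acylation with anhydride 19 as in step 11 gives the diethylsilyl triyne F10. Cyclotrimerization as in step 12 gives the diethyl oxasilole depsidone F11. Oxidation with 30% H2O2 and KHCO3 in THF at rt then delivers 22.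

**Further compounds**

F1 | step 12 | allyl but-2-ynoate | CC#CC(=O)OCC=C
F2 | step 12 | allyl ester diaryl ether (ring A with oxasilole, methyl and allyl ester; ring C with 7-allyloxy) | C=CCOC(=O)c1c(C)cc2[Si](C(C)C)(C(C)C)OCc2c1Oc1c(OCC=C)cc2OC(C)(C)CC(=O)c2c1C
F3 | step 12 | hydroxy acid (ring A carboxylic acid, ring C 7-OH) | OC(=O)c1c(C)cc2[Si](C(C)C)(C(C)C)OCc2c1Oc1c(O)cc2OC(C)(C)CC(=O)c2c1C
F4 | step 5 | 7-(allyloxy)-6-[(E)-1,2-dichlorovinyloxy]-2,2,5-trimethylchroman-4-one | C=CCOc1cc2OC(C)(C)CC(=O)c2c(C)c1O/C(Cl)=C\Cl
F5 | step 5 | 7-(allyloxy)-4-(tert-butyldimethylsilyloxy)-6-[(E)-1,2-dichlorovinyloxy]-2,2,5-trimethyl-2H-chromene | C=CCOc1cc2OC(C)(C)C=C(O[Si](C)(C)C(C)(C)C)c2c(C)c1O/C(Cl)=C\Cl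
F6 | step 5 | 3-{[7-(allyloxy)-4-(tert-butyldimethylsilyloxy)-2,2,5-trimethyl-2H-chromen-6-yl]oxy}prop-2-yn-1-ol | C=CCOc1cc2OC(C)(C)C=C(O[Si](C)(C)C(C)(C)C)c2c(C)c1OC#CCO
F7 | step 13 | chloro(diethyl)ethynylsilane | CC[Si](Cl)(CC)C#C
F8 | step 13 | 7-(allyloxy)-6-{[3-(diethylethynylsilyloxy)prop-1-yn-1-yl]oxy}-2,2,5-trimethylchroman-4-one | C=CCOc1cc2OC(C)(C)CC(=O)c2c(C)c1OC#CCO[Si](CC)(CC)C#C
F9 | step 13 | 6-{[3-(diethylethynylsilyloxy)prop-1-yn-1-yl]oxy}-7-hydroxy-2,2,5-trimethylchroman-4-one | Oc1cc2OC(C)(C)CC(=O)c2c(C)c1OC#CCO[Si](CC)(CC)C#C
F10 | step 13 | 7-(but-2-ynoyloxy)-6-{[3-(diethylethynylsilyloxy)prop-1-yn-1-yl]oxy}-2,2,5-trimethylchroman-4-one | CC#CC(=O)Oc1cc2OC(C)(C)CC(=O)c2c(C)c1OC#CCO[Si](CC)(CC)C#C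
F11 | step 13 | diethyl oxasilole-fused depsidone | Cc1cc2c(CO[Si]2(CC)CC)c2c1C(=O)Oc1cc3OC(C)(C)CC(=O)c3c(C)c1O2
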